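**Retrosynthetic overview**
1. Prokinawan (14) ⇐ global fluoride desilylation of the tetrasilylated (2S)-flavanone 13.
2. C2–aryl bond and the only stereocentre ⇐ Rh(I)/chiral bisphosphine asymmetric 1,4-addition of arylboronic acid 7 to the fully elaborated 6-alkylchromone 12 (no chalcone, no resolution).
3. C6–side-chain bond ⇐ Stille coupling of 6-iodochromone 10 (made by 5-OH-directed iodination) with the E-allylstannane 4.
4. Stannane 4 ⇐ geraniol by terminal-selective hydration; boronic acid 7 ⇐ 4-bromocatechol.
5. Ring order: the A/C chromone bicycle is bought intact, the side chain is attached next, and the B ring is appended last, which converts the flat pyranone into the stereodefined C ring.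

Assumption: 5,7-dihydroxychromone is treated as a catalogue starting material. The target is (2S) with an E side-chain olefin, as read from the SMILES.

**Route**

Step 1
Reactants: 1, geraniol
Product: 2, (2E)-3,7-dimethyloct-2-ene-1,7-diol
Conditions: Hg(OAc)2 (1.0 equiv), THF–H2O 1:1, rt; then 3 M NaOH, NaBH4, 0 °C
Reagents that add atoms: water, O
Why: Markovnikov oxymercuration–demercuration occurs at the remote, more electron-rich 6,7-alkene (the 2,3-alkene is inductively deactivated by the allylic oxygen), giving the tertiary alcohol and leaving the 2E geometry untouched.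

Step 2
Reactants: 2, (2E)-3,7-dimethyloct-2-ene-1,7-diol
Product: 3, (6E)-8-chloro-2,6-dimethyloct-6-en-2-ol
Conditions: MsCl, LiCl, s-collidine, DMF, 0 °C
Reagents that add atoms: lithium chloride, [Li+].[Cl-] (MsCl, CS(=O)(=O)Cl, is the activator and its chloride can also be incorporated)
Why: Collington–Meyers chlorination (in situ mesylate, SN2 by chloride) converts only the primary allylic OH, without allylic transposition or E/Z loss; the tertiary OH is not mesylated at 0 °C.

Step 3
Reactants: 3, (6E)-8-chloro-2,6-dimethyloct-6-en-2-ol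
Product: 4, (6E)-2,6-dimethyl-8-(tributylstannyl)oct-6-en-2-ol
Conditions: Bu3SnLi (2.2 equiv, from Bu3SnH + LDA), THF, −78 → −20 °C
Reagents that add atoms: tributylstannyllithium, [Li][Sn](CCCC)(CCCC)CCCC (from tributyltin hydride, CCCC[SnH](CCCC)CCCC)
Why: SN2 stannylation of a primary allylic chloride by the stannyl anion (the first equivalent only deprotonates the tertiary OH) gives the linear E-allylstannane with retained geometry.

Step 4
Reactants: 5, 4-bromocatechol
Product: 6, 4-bromo-1,2-bis(tert-butyldimethylsilyloxy)benzene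
Conditions: TBSCl (2.3 equiv), imidazole, DMF, rt
Reagents that add atoms: TBSCl, CC(C)(C)[Si](C)(C)Cl
Why: Standard imidazole-promoted O-silylation of both phenols.

Step 5
Reactants: 6, 4-bromo-1,2-bis(tert-butyldimethylsilyloxy)benzene
Product: 7, [3,4-bis(tert-butyldimethylsilyloxy)phenyl]boronic acid
Conditions: B(OiPr)3, then n-BuLi (in situ quench), THF–toluene, −78 °C; aq NH4Cl
Reagents that add atoms: triisopropyl borate, CC(C)OB(OC(C)C)OC(C)C; water, O
Why: Br/Li exchange with immediate borate trapping and mild hydrolysis gives the boronic acid; aryl TBS ethers tolerate n-BuLi at −78 °C and the neutral work-up.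

Step 6
Reactants: 8, 5,7-dihydroxy-4H-chromen-4-one
Product: 9, 5-hydroxy-7-(triisopropylsilyloxy)-4H-chromen-4-one
Conditions: TIPSCl (1.05 equiv), imidazole, DMF, 0 °C → rt
Reagents that add atoms: TIPSCl, CC(C)[Si](Cl)(C(C)C)C(C)C
Why: Selective O-silylation of the acidic, unhindered 7-OH; the 5-OH is locked in a hydrogen bond to C4=O and stays free.

Step 7
Reactants: 9, 5-hydroxy-7-(triisopropylsilyloxy)-4H-chromen-4-one
Product: 10, 5-hydroxy-6-iodo-7-(triisopropylsilyloxy)-4H-chromen-4-one
Conditions: BnMe3N·ICl2 (1.05 equiv), CaCO3, CH2Cl2–MeOH, rt, dark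
Reagents that add atoms: benzyltrimethylammonium dichloroiodate, C[N+](C)(C)Cc1ccccc1.Cl[I-]Cl
Why: Electrophilic aromatic iodination with a phenol-ortho-selective reagent goes to C6, ortho to the free chelated 5-OH (5-hydroxy-7-alkoxy chromones/flavones iodinate at C6, whereas 5-O-alkyl analogues go to C8); the pyranone C3 is far less nucleophilic, and CaCO3 buffering protects the TIPS ether.

Step 8
Reactants: 10, 5-hydroxy-6-iodo-7-(triisopropylsilyloxy)-4H-chromen-4-one; 4, (6E)-2,6-dimethyl-8-(tributylstannyl)oct-6-en-2-ol (1.6 equiv)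
Product: 11, 5-hydroxy-6-[(2E)-7-hydroxy-3,7-dimethyloct-2-en-1-yl]-7-(triisopropylsilyloxy)-4H-chromen-4-one
Conditions: Pd2(dba)3 (5 mol %), P(2-furyl)3 (20 mol %), degassed DMF, 70 °C
Reagents that add atoms: none
Why: Stille coupling — oxidative addition at C–I, allyl transfer from tin, and reductive elimination at the unsubstituted allyl terminus give the linear product with the E-trisubstituted alkene preserved; the base-free medium spares the chromone, the aryl silyl ether and the free OH groups.

Step 9
Reactants: 11, 5-hydroxy-6-[(2E)-7-hydroxy-3,7-dimethyloct-2-en-1-yl]-7-(triisopropylsilyloxy)-4H-chromen-4-one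
Product: 12, 5-(tert-butyldimethylsilyloxy)-6-[(2E)-7-hydroxy-3,7-dimethyloct-2-en-1-yl]-7-(triisopropylsilyloxy)-4H-chromen-4-one
Conditions: NaH (1.05 equiv), THF, 0 °C; TBSCl (1.1 equiv), 0 °C → rt
Reagents that add atoms: TBSCl, CC(C)(C)[Si](C)(C)Cl
Why: One equivalent of base deprotonates only the phenol (about 7–8 pKa units more acidic than the tertiary alcohol) and the phenoxide is O-silylated, masking the acidic chelated OH that would otherwise form a deactivated phenoxide and quench Rh–OH in the next step.

Step 10
Reactants: 12, 5-(tert-butyldimethylsilyloxy)-6-[(2E)-7-hydroxy-3,7-dimethyloct-2-en-1-yl]-7-(triisopropylsilyloxy)-4H-chromen-4-one; 7, [3,4-bis(tert-butyldimethylsilyloxy)phenyl]boronic acid (3 equiv)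
Product: 13, (2S)-2-[3,4-bis(tert-butyldimethylsilyloxy)phenyl]-5-(tert-butyldimethylsilyloxy)-6-[(2E)-7-hydroxy-3,7-dimethyloct-2-en-1-yl]-7-(triisopropylsilyloxy)chroman-4-one
Conditions: [RhCl(C2H4)2]2 (2.5 mol %), (S)-MeO-F12-BIPHEP (5.5 mol %), KOH (10 mol %), toluene–H2O 10:1, 30 °C
Reagents that add atoms: none
Why: Hayashi–Miyaura Rh(I)-catalysed asymmetric 1,4-addition — the aryl–Rh(P*P) species inserts the chromone C2=C3 on one enantioface and the oxa-π-allyl rhodium is hydrolysed, so the (S)-biaryl bisphosphine sets C2 as S (same facial sense as (S)-BINAP giving (S)-3-arylcyclohexanone), while the electron-poor ligand speeds insertion at low temperature and suppresses 1,2-addition and ring opening; the unactivated trisubstituted alkene, tertiary OH and silyl ethers are inert.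

Step 11
Reactants: 13, the tetrasilylated (2S)-flavanone
Product: 14, Prokinawan, (2S)-2-(3,4-dihydroxyphenyl)-5,7-dihydroxy-6-[(2E)-7-hydroxy-3,7-dimethyloct-2-en-1-yl]chroman-4-one
Conditions: TBAF (6 equiv), AcOH (6 equiv), degassed THF, 0 °C; pH 5 buffer work-up
Reagents that add atoms: none
Why: Fluoride-mediated cleavage of all four aryl silyl ethers; AcOH buffering keeps the medium non-basic so the flavanone cannot racemise by retro-oxa-Michael opening, and the tertiary alcohol and alkene are untouched.

**Compound list**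
1 | geraniol | CC(C)=CCC/C(C)=C/CO | starting material
2 | (2E)-3,7-dimethyloct-2-ene-1,7-diol | CC(C)(O)CCC/C(C)=C/CO | intermediate
3 | (6E)-8-chloro-2,6-dimethyloct-6-en-2-ol | CC(C)(O)CCC/C(C)=C/CCl | intermediate
4 | (6E)-2,6-dimethyl-8-(tributylstannyl)oct-6-en-2-ol | CC(C)(O)CCC/C(C)=C/C[Sn](CCCC)(CCCC)CCCC | intermediate
5 | 4-bromocatechol | Oc1ccc(Br)cc1O | starting material
6 | 4-bromo-1,2-bis(tert-butyldimethylsilyloxy)benzene | CC(C)(C)[Si](C)(C)Oc1ccc(Br)cc1O[Si](C)(C)C(C)(C)C | intermediate
7 | [3,4-bis(tert-butyldimethylsilyloxy)phenyl]boronic acid | CC(C)(C)[Si](C)(C)Oc1ccc(B(O)O)cc1O[Si](C)(C)C(C)(C)C | intermediate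
8 | 5,7-dihydroxy-4H-chromen-4-one | O=c1ccoc2cc(O)cc(O)c12 | starting material
9 | 5-hydroxy-7-(triisopropylsilyloxy)-4H-chromen-4-one | O=c1ccoc2cc(O[Si](C(C)C)(C(C)C)C(C)C)cc(O)c12 | intermediate
10 | 5-hydroxy-6-iodo-7-(triisopropylsilyloxy)-4H-chromen-4-one | O=c1ccoc2cc(O[Si](C(C)C)(C(C)C)C(C)C)c(I)c(O)c12 | intermediate
11 | 5-hydroxy-6-[(2E)-7-hydroxy-3,7-dimethyloct-2-en-1-yl]-7-(triisopropylsilyloxy)-4H-chromen-4-one | C/C(=C\Cc1c(O[Si](C(C)C)(C(C)C)C(C)C)cc2occc(=O)c2c1O)CCCC(C)(C)O | intermediate
12 | 5-(tert-butyldimethylsilyloxy)-6-[(2E)-7-hydroxy-3,7-dimethyloct-2-en-1-yl]-7-(triisopropylsilyloxy)-4H-chromen-4-one | C/C(=C\Cc1c(O[Si](C(C)C)(C(C)C)C(C)C)cc2occc(=O)c2c1O[Si](C)(C)C(C)(C)C)CCCC(C)(C)O | intermediate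
13 | (2S)-2-[3,4-bis(tert-butyldimethylsilyloxy)phenyl]-5-(tert-butyldimethylsilyloxy)-6-[(2E)-7-hydroxy-3,7-dimethyloct-2-en-1-yl]-7-(triisopropylsilyloxy)chroman-4-one | C/C(=C\Cc1c(O[Si](C(C)C)(C(C)C)C(C)C)cc2c(c1O[Si](C)(C)C(C)(C)C)C(=O)C[C@@H](c1ccc(O[Si](C)(C)C(C)(C)C)c(O[Si](C)(C)C(C)(C)C)c1)O2)CCCC(C)(C)O | intermediate
14 | Prokinawan, (2S)-2-(3,4-dihydroxyphenyl)-5,7-dihydroxy-6-[(2E)-7-hydroxy-3,7-dimethyloct-2-en-1-yl]chroman-4-one | C/C(=C\Cc1c(O)cc2c(c1O)C(=O)C[C@@H](c1ccc(O)c(O)c1)O2)CCCC(C)(C)O | target

**Totals**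
Total steps: 11 (3 for the stannane, 2 for the boronic acid, 6 on the chromone line).
Longest linear sequence: 7 steps (geraniol → 2 → 3 → 4 → 11 → 12 → 13 → 14); 6 steps from 5,7-dihydroxychromone.

**Three steps most likely to fail**
1. Step 10 (asymmetric 1,4-arylation). The chromone is donor-rich and 5,6,7-trisubstituted, so the risks are slow insertion, protodeboronation, ring-opened chalcone, and an enantioselectivity or facial sense that differs from the simple-enone model. Fallback: reverse the order — run the asymmetric arylation on the side-chain-free 5,7-diprotected chromone (closest to precedent substrates), then unmask 5-OH, iodinate C6 of the flavanone and attach the side chain by the same base-free Stille coupling, which does not endanger C2.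
2. Step 7 (C6 versus C8 iodination). Fallback: fix the regiochemistry by symmetry — lithiate 3,5-bis(MOMO)phenyl TIPS ether between the two OMOM groups, transmetalate to copper and alkylate (SN2) with chloride 3 (tertiary OH as its TES ether), then annulate the pyranone onto the single phenol, whose two ortho positions are equivalent, so only the 6-substituted chromone can form.
3. Step 8 (Stille coupling). The iodide is di-ortho-substituted, and linear/branched selectivity, E/Z erosion and protodestannylation by the free phenol are all possible. Fallback: invert the polarity — Miyaura borylation of 10 to the 6-boronate, then Pd-catalysed allyl–aryl coupling with the allylic tert-butyl carbonate of diol 2 (π-allyl electrophile, aryl delivered to the unsubstituted terminus), which also removes tin from the route.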